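**Retrosynthetic overview**

1. Target (azulene numbering: C3 carbinol, C3a–H, C4 ester carbon, C5=C6 olefin, C8a quaternary methyl) ⇐ acylation of the 3,4-diol ⇐ hydroxyl-directed reduction of the C4 ketone ⇐ isopropyl-metal addition to the C3 carbonyl of a bicyclic silyl vinylogous ester; the angular C8a methyl fixes C3, and C3 then fixes C3a and C4.
2. Five-membered ring ⇐ Dieckmann-type closure (C3–C3a) of a monocyclic 3-methylcyclohept-2-enone carrying a propanoate chain on the quaternary carbon.
3. Seven-membered ring ⇐ one-carbon ring enlargement (key step): C5 is brought in as a bis(phenylthio)methyl group on the C4 carbonyl of a 2-methylcyclohexanone, and a copper-triggered 1,2-shift makes the C5–C6 bond; the sulfur left on C5 is then expelled to give C5=C6.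
4. Enabling feature: in the seven-membered ring only the unsubstituted C5–H separates the oxygenated C4 from the methyl-bearing C6, so ring atoms C3a, C4, C6, C7, C8 and C8a are a 2-methylcyclohexanone whose C4–C6 bond can take up C5, the C4 oxygen supplying the push for the shift.
5. C8a ⇐ copper-catalysed asymmetric conjugate addition to 3-methylcyclohex-2-enone; ring order: six-membered ring (purchased), seven-membered ring (step 5), five-membered ring (step 8).

Key step: step 5

Remark: locants in names and comments follow the azulene numbering of the target also where lower locants are possible, and the antipode of the chiral carbene ligand in step 1 is taken to be the one that gives the S ketone, with enantiomeric enrichment by recrystallisation of a solid intermediate if required.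

**Route**

Step 1
Reactants: 1 3-methylcyclohex-2-en-1-one; 2 but-3-en-1-ylmagnesium bromide
Product: 3 (3S)-3-(but-3-en-1-yl)-3-methylcyclohexan-1-one
Conditions: Cu(OTf)2 (3 mol %), chiral C2-symmetric imidazolinium chloride (carbene ligand precursor, 4 mol %), Et2O, 0 °C; then 1 M HCl
Reagents that add atoms: none
Why: Copper/N-heterocyclic-carbene-catalysed asymmetric conjugate addition of Grignard reagents to β-methyl cyclohexenones is an established route to all-carbon quaternary centres, and the chiral carbene ligand should deliver the butenyl group to one enantioface of the enone, which sets the future C8a.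

Step 2
Reactants: 3 (3S)-3-(but-3-en-1-yl)-3-methylcyclohexan-1-one
Product: 4 (5R)-5-(but-3-en-1-yl)-2,5-dimethylcyclohexan-1-one (C2 epimers; same spatial arrangement at the quaternary carbon as in 3, the descriptor changes with the CIP priorities)
Conditions: LiN(iPr)2, THF, −78 °C; then MeI, −78 to 0 °C
Reagents that add atoms: iodomethane, CI
Why: Kinetic enolisation by the hindered amide should occur at the α-methylene remote from the quaternary carbon and C-methylation (enolate alkylation) then places the methyl group on the future C6, whose configuration is irrelevant because this carbon later becomes trigonal.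

Step 3
Reactants: 4 (5R)-5-(but-3-en-1-yl)-2,5-dimethylcyclohexan-1-one
Product: 5 methyl 3-[(1S)-1,4-dimethyl-3-oxocyclohexyl]propanoate (C4 epimers)
Conditions: O3, NaOH (2.5 M in MeOH), CH2Cl2, −78 °C
Reagents that add atoms: ozone, [O-][O+]=O; methanol, CO
Why: Ozonolysis in methanolic NaOH should convert the terminal alkene directly into the methyl ester (oxidative cleavage, trapping of the carbonyl oxide by methanol, base-induced dehydration of the methoxy hydroperoxide), the ketone being inert to ozone.

Step 4
Reactants: 5 methyl 3-[(1S)-1,4-dimethyl-3-oxocyclohexyl]propanoate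
Product: 6 methyl 3-[(1S)-3-[bis(phenylsulfanyl)methyl]-3-hydroxy-1,4-dimethylcyclohexyl]propanoate (diastereomer mixture at C3 and C4 of the ring)
Conditions: (PhS)2CH2, n-BuLi, THF, 0 °C; then 5, −78 °C; AcOH
Reagents that add atoms: bis(phenylsulfanyl)methane, C(Sc1ccccc1)Sc1ccccc1
Why: The sulfur-stabilised carbanion should add to the ketone far faster than to the ester (1,2-carbonyl addition) and delivers the future C5 at the dithioacetal oxidation level, the configuration of the new carbinol being without consequence.

Step 5
Reactants: 6 methyl 3-[(1S)-3-[bis(phenylsulfanyl)methyl]-3-hydroxy-1,4-dimethylcyclohexyl]propanoate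
Product: 8 methyl 3-[(1S)-1,5-dimethyl-3-oxo-4-(phenylsulfanyl)cycloheptyl]propanoate (diastereomer mixture at C4 and C5 of the ring), via thionium ion 7 (not isolated)
Conditions: (CuOTf)2·C6H6, iPr2NEt, benzene–THF, 25 to 60 °C
Reagents that add atoms: none
Why: CuOTf, a thiophilic salt of monovalent copper, pulls one phenylthiolate off the dithioacetal to give the sulfur-stabilised carbocation 7, and the ring bond from the carbinol carbon (future C4) to the methyl-bearing methine (future C6) then migrates to this cationic carbon (future C5) as the hydroxyl becomes the ketone, a semipinacol 1,2-shift. The closest known reaction type is the copper-triflate-induced ring enlargement of 1-[bis(phenylthio)methyl]cycloalkanols to 2-(phenylthio)cycloalkanones, a sulfur-assisted relative of the Tiffeneau–Demjanov homologation. The seven-membered ring is closed by ring enlargement, that is by a suprafacial three-centre 1,2-alkyl shift that makes the C5–C6 bond while the C4–C6 bond breaks, so no exo or endo cyclisation mode applies. The migrating methine keeps its configuration and the new sulfur-bearing centre C5 forms without control, but both become trigonal in step 7 and do not matter. The step needs the methyl-substituted methine and not the methylene next to the quaternary carbon to migrate, which the higher migratory aptitude of the more substituted carbon in cationic 1,2-shifts should secure, and it needs the shift to outrun closure to an α-thio epoxide, which the amine-buffered, non-nucleophilic medium should favour.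

Step 6
Reactants: 8 methyl 3-[(1S)-1,5-dimethyl-3-oxo-4-(phenylsulfanyl)cycloheptyl]propanoate
Product: 9 methyl 3-[(1S)-1,5-dimethyl-3-oxo-4-(phenylsulfinyl)cycloheptyl]propanoate (diastereomer mixture)
Conditions: mCPBA (1.0 equiv), CH2Cl2, −78 °C
Reagents that add atoms: 3-chloroperbenzoic acid, OOC(=O)c1cccc(Cl)c1
Why: One equivalent of peracid at low temperature should oxidise the sulfide to the sulfoxide much faster than the ketone undergoes Baeyer–Villiger oxidation (chemoselective S-oxidation).

Step 7
Reactants: 9 methyl 3-[(1S)-1,5-dimethyl-3-oxo-4-(phenylsulfinyl)cycloheptyl]propanoate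
Product: 10 methyl 3-[(1S)-1,5-dimethyl-3-oxocyclohept-4-en-1-yl]propanoate
Conditions: toluene, CaCO3, 100 °C
Reagents that add atoms: none
Why: Thermal syn-elimination of the α-sulfinyl ketone (sulfoxide pyrolysis) can only engage the hydrogen on the methyl-bearing carbon and should give the conjugated trisubstituted C5=C6 enone, the readily epimerised sulfur-bearing carbon letting every diastereomer reach the syn-periplanar geometry.

Step 8
Reactants: 10 methyl 3-[(1S)-1,5-dimethyl-3-oxocyclohept-4-en-1-yl]propanoate
Product: 11 (8aS)-4-hydroxy-6,8a-dimethyl-1,7,8,8a-tetrahydroazulen-3(2H)-one (enol form of the bicyclic 3,4-dione)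
Conditions: KOtBu (2.2 equiv), THF, 0 °C to rt; then 1 M HCl
Reagents that add atoms: none
Why: Under equilibrating alkoxide conditions the α′-enolate of the enone should attack the ester in a 5-exo-trig Dieckmann-type (intramolecular Claisen) condensation, and irreversible deprotonation of the resulting β-diketone drives closure of the five-membered ring without creating a stereocentre.

Step 9
Reactants: 11 (8aS)-4-hydroxy-6,8a-dimethyl-1,7,8,8a-tetrahydroazulen-3(2H)-one
Product: 12 (8aS)-4-[(tert-butyldimethylsilyl)oxy]-6,8a-dimethyl-1,7,8,8a-tetrahydroazulen-3(2H)-one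
Conditions: TBSCl, imidazole, DMF, 0 °C to rt
Reagents that add atoms: tert-butyldimethylsilyl chloride, CC(C)(C)[Si](C)(C)Cl
Why: O-Silylation should trap the through-conjugated enol whose hydroxyl sits on C4 (cyclopentanone carbonyl retained, enol double bond exocyclic to the five-membered ring and conjugated with C5=C6), giving a silyl vinylogous ester in which only the C3 carbonyl remains free (enol silylation).

Step 10
Reactants: 12 (8aS)-4-[(tert-butyldimethylsilyl)oxy]-6,8a-dimethyl-1,7,8,8a-tetrahydroazulen-3(2H)-one
Product: 14 (3R,3aR,8aS)-3-hydroxy-6,8a-dimethyl-3-(propan-2-yl)-2,3,3a,7,8,8a-hexahydroazulen-4(1H)-one, via tertiary alkoxide 13 (not isolated)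
Conditions: iPrMgCl, CeCl3, THF, −78 °C; then AcOH, Bu4NF, THF, 0 °C
Reagents that add atoms: isopropylmagnesium chloride, CC(C)[Mg]Cl
Why: The organocerium reagent should add 1,2 to the only free carbonyl of the vinylogous ester, as in the first stage of a Stork–Danheiser sequence, from the face opposite the axial angular methyl on C8a (hydroxyl cis to that methyl), and buffered fluoride then unveils the C4 ketone while the epimerisable C3a–H is expected to settle trans to the angular methyl, where C4 lies cis to the hydrogen-bonding hydroxyl and away from the isopropyl group.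

Step 11
Reactants: 14 (3R,3aR,8aS)-3-hydroxy-6,8a-dimethyl-3-(propan-2-yl)-2,3,3a,7,8,8a-hexahydroazulen-4(1H)-one
Product: 15 (3R,3aS,4S,8aS)-6,8a-dimethyl-3-(propan-2-yl)-1,2,3,3a,4,7,8,8a-octahydroazulene-3,4-diol
Conditions: Me4NBH(OAc)3, MeCN–AcOH, −30 °C
Reagents that add atoms: none
Why: In the Evans–Saksena reduction the triacetoxyborohydride exchanges onto the C3 hydroxyl and should deliver hydride intramolecularly to the C4 carbonyl from the face on which that oxygen sits, giving the 1,3-anti diol with the 4S carbinol and clean 1,2-selectivity for the enone.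

Step 12
Reactants: 15 (3R,3aS,4S,8aS)-6,8a-dimethyl-3-(propan-2-yl)-1,2,3,3a,4,7,8,8a-octahydroazulene-3,4-diol; 16 4-methoxybenzoyl chloride
Product: 17 (3R,3aS,4S,8aS)-3-hydroxy-6,8a-dimethyl-3-(propan-2-yl)-1,2,3,3a,4,7,8,8a-octahydroazulen-4-yl 4-methoxybenzoate
Conditions: pyridine, DMAP (cat.), CH2Cl2, 0 °C to rt
Reagents that add atoms: none
Why: DMAP-catalysed acylation should esterify the secondary allylic hydroxyl and leave the hindered tertiary hydroxyl untouched (chemoselective esterification).

**Compound list**

1 | 3-methylcyclohex-2-en-1-one | CC1=CC(=O)CCC1 | starting material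
2 | but-3-en-1-ylmagnesium bromide | C=CCC[Mg]Br | starting material
3 | (3S)-3-(but-3-en-1-yl)-3-methylcyclohexan-1-one | C=CCC[C@@]1(C)CC(=O)CCC1 | intermediate
4 | (5R)-5-(but-3-en-1-yl)-2,5-dimethylcyclohexan-1-one (C2 epimers) | C=CCC[C@@]1(C)CC(=O)C(C)CC1 | intermediate
5 | methyl 3-[(1S)-1,4-dimethyl-3-oxocyclohexyl]propanoate (C4 epimers) | COC(=O)CC[C@@]1(C)CC(=O)C(C)CC1 | intermediate
6 | methyl 3-[(1S)-3-[bis(phenylsulfanyl)methyl]-3-hydroxy-1,4-dimethylcyclohexyl]propanoate (diastereomer mixture) | COC(=O)CC[C@@]1(C)CC(O)(C(Sc2ccccc2)Sc2ccccc2)C(C)CC1 | intermediate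
7 | S-phenyl thionium ion formed from 6 by loss of phenylthiolate | COC(=O)CC[C@@]1(C)CC(O)(C=[S+]c2ccccc2)C(C)CC1 | intermediate
8 | methyl 3-[(1S)-1,5-dimethyl-3-oxo-4-(phenylsulfanyl)cycloheptyl]propanoate (diastereomer mixture) | COC(=O)CC[C@@]1(C)CC(=O)C(Sc2ccccc2)C(C)CC1 | intermediate
9 | methyl 3-[(1S)-1,5-dimethyl-3-oxo-4-(phenylsulfinyl)cycloheptyl]propanoate (diastereomer mixture) | COC(=O)CC[C@@]1(C)CC(=O)C(S(=O)c2ccccc2)C(C)CC1 | intermediate
10 | methyl 3-[(1S)-1,5-dimethyl-3-oxocyclohept-4-en-1-yl]propanoate | COC(=O)CC[C@@]1(C)CC(=O)C=C(C)CC1 | intermediate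
11 | (8aS)-4-hydroxy-6,8a-dimethyl-1,7,8,8a-tetrahydroazulen-3(2H)-one | CC1=CC(O)=C2C(=O)CC[C@]2(C)CC1 | intermediate
12 | (8aS)-4-[(tert-butyldimethylsilyl)oxy]-6,8a-dimethyl-1,7,8,8a-tetrahydroazulen-3(2H)-one | CC1=CC(O[Si](C)(C)C(C)(C)C)=C2C(=O)CC[C@]2(C)CC1 | intermediate
13 | (3R,8aS)-4-[(tert-butyldimethylsilyl)oxy]-6,8a-dimethyl-3-(propan-2-yl)-1,2,3,7,8,8a-hexahydroazulen-3-ol (formed as its metal alkoxide, drawn as the alcohol) | CC1=CC(O[Si](C)(C)C(C)(C)C)=C2[C@](O)(C(C)C)CC[C@]2(C)CC1 | intermediate
14 | (3R,3aR,8aS)-3-hydroxy-6,8a-dimethyl-3-(propan-2-yl)-2,3,3a,7,8,8a-hexahydroazulen-4(1H)-one (C3a–H trans to the C8a methyl) | O=C1C=C(C)CC[C@@]2(C)CC[C@@](O)(C(C)C)[C@H]12 | intermediate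
15 | (3R,3aS,4S,8aS)-6,8a-dimethyl-3-(propan-2-yl)-1,2,3,3a,4,7,8,8a-octahydroazulene-3,4-diol | O[C@H]1C=C(C)CC[C@@]2(C)CC[C@@](O)(C(C)C)[C@H]12 | intermediate
16 | 4-methoxybenzoyl chloride | COc1ccc(C(=O)Cl)cc1 | starting material
17 | (3R,3aS,4S,8aS)-3-hydroxy-6,8a-dimethyl-3-(propan-2-yl)-1,2,3,3a,4,7,8,8a-octahydroazulen-4-yl 4-methoxybenzoate | COc1ccc(C(=O)O[C@H]2C=C(C)CC[C@@]3(C)CC[C@@](O)(C(C)C)[C@H]23)cc1 | target

Total step count: 12. Longest linear sequence: 12 steps (1 to 17).

**Steps most likely to fail**

Step 5 (ring enlargement). The thionium ion may be captured by the neighbouring hydroxyl (epoxide closure and hydride shift) or the wrong ring bond may migrate, so that the enlargement is slow or unselective. The fallback replaces the cationic shift by a radical siloxycyclopropane ring expansion; it sets out from 5 and comes back at 10. Compound 5 is converted under equilibrating conditions (TMSCl, NaI, Et3N, MeCN) into the more substituted silyl enol ether methyl 3-[(1S)-1,4-dimethyl-3-[(trimethylsilyl)oxy]cyclohex-3-en-1-yl]propanoate F1. Simmons–Smith cyclopropanation (Et2Zn, CH2I2) gives methyl 3-[(3S)-3,6-dimethyl-1-[(trimethylsilyl)oxy]bicyclo[4.1.0]heptan-3-yl]propanoate F2. FeCl3 in DMF opens the internal cyclopropane bond by alkoxy-radical β-scission to the β-chloro ketone methyl 3-[(1R)-5-chloro-1,5-dimethyl-3-oxocycloheptyl]propanoate F3, and NaOAc in MeOH eliminates hydrogen chloride to give 10.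

Step 10 (isopropyl addition and C3a equilibration). The organometallic may attack syn to the angular methyl, may add in conjugate fashion with loss of the silyloxy group, or may react through the regioisomeric silyl ether after an oxygen-to-oxygen silyl shift; the C3a epimers may also fail to equilibrate cleanly. The fallback installs the isopropyl group before the five-membered ring is closed and makes the C3–C3a bond by an aldol addition under thermodynamic control; it sets out from 10, comes back at 14 and also bypasses steps 8 and 9. Saponification (LiOH, THF–H2O) gives 3-[(1S)-1,5-dimethyl-3-oxocyclohept-4-en-1-yl]propanoic acid F4. Thioesterification (EtSH, DCC, DMAP) gives S-ethyl 3-[(1S)-1,5-dimethyl-3-oxocyclohept-4-en-1-yl]propanethioate F5. Fukuyama coupling (iPrZnI, PdCl2(PPh3)2, toluene) gives (6S)-3,6-dimethyl-6-(4-methyl-3-oxopentyl)cyclohept-2-en-1-one F6. A catalytic amount of KOtBu in t-BuOH–THF at 0 °C should then equilibrate F6 through reversible aldol addition to the hydrogen-bonded, trans-fused ketol 14, in which the isopropyl group lies anti to the angular methyl.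

Step 11 (directed reduction). Ligand exchange at the hindered tertiary hydroxyl may be slow, so that hydride is delivered externally with poor or opposite facial selectivity. The fallback sets the C4 configuration by SN2 inversion instead of by directed hydride delivery; it sets out from 14, comes back at 17 and replaces step 12 as well. Luche reduction (NaBH4, CeCl3·7H2O, MeOH, −78 °C) should deliver hydride to the open face next to the axial C3a–H and give (3R,3aS,4R,8aS)-6,8a-dimethyl-3-(propan-2-yl)-1,2,3,3a,4,7,8,8a-octahydroazulene-3,4-diol F7. Mitsunobu esterification of its secondary hydroxyl with 4-methoxybenzoic acid (PPh3, DIAD, toluene) inverts C4 and gives 17 directly.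

Further compounds
F1 | step 5 | methyl 3-[(1S)-1,4-dimethyl-3-[(trimethylsilyl)oxy]cyclohex-3-en-1-yl]propanoate | COC(=O)CC[C@@]1(C)CC(O[Si](C)(C)C)=C(C)CC1
F2 | step 5 | methyl 3-[(3S)-3,6-dimethyl-1-[(trimethylsilyl)oxy]bicyclo[4.1.0]heptan-3-yl]propanoate | COC(=O)CC[C@@]1(C)CC2(O[Si](C)(C)C)CC2(C)CC1
F3 | step 5 | methyl 3-[(1R)-5-chloro-1,5-dimethyl-3-oxocycloheptyl]propanoate | COC(=O)CC[C@@]1(C)CC(=O)CC(C)(Cl)CC1
F4 | step 10 | 3-[(1S)-1,5-dimethyl-3-oxocyclohept-4-en-1-yl]propanoic acid | OC(=O)CC[C@@]1(C)CC(=O)C=C(C)CC1
F5 | step 10 | S-ethyl 3-[(1S)-1,5-dimethyl-3-oxocyclohept-4-en-1-yl]propanethioate | CCSC(=O)CC[C@@]1(C)CC(=O)C=C(C)CC1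
F6 | step 10 | (6S)-3,6-dimethyl-6-(4-methyl-3-oxopentyl)cyclohept-2-en-1-one | CC(C)C(=O)CC[C@@]1(C)CC(=O)C=C(C)CC1
F7 | step 11 | (3R,3aS,4R,8aS)-6,8a-dimethyl-3-(propan-2-yl)-1,2,3,3a,4,7,8,8a-octahydroazulene-3,4-diol | O[C@@H]1C=C(C)CC[C@@]2(C)CC[C@@](O)(C(C)C)[C@H]12
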